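**Retrosynthetic overview**

1. Target 30 (5S,6R,7S,8S) comes from 29 by MOM removal and 29 from 5-ketone 28 by Luche reduction, which resets C5. The pyranone ring (O1, C2, C3, C4) of 26 is annulated onto the C8a ketone and C4a methylene of cyclohexanone 20 by an enamine–acylketene [4+2] addition.
2. Feature: the carbocycle C4a–C5–C6–C7–C8–C8a is a masked 2-deoxyinosose. C6, C7 and C8 carry the O2/O3/O4 pattern of D-altrose (C2–C4), C8a is a latent ketone (sugar C5) and C4a its α-CH2 (sugar C6), so C4a–C5 is an aldol bond.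
3. Key disconnection: cyclohexanone 19 from methyl 4-O-aryl-hex-5-enopyranoside 16 by Ferrier carbocyclisation (divalent mercury, water), with the C8–O–aryl ether already placed on O4.
4. 16 comes from altroside 8 (made from the commercial glucoside acetal 1 by epoxide formation and trans-diaxial opening) and iodochromone 12 (from paeonol 9) by Ullmann-type etherification. The side-chain donor 23 comes from dioxinone 22.
5. Order of ring formation: chromone of the aryl unit (step 9), carbocycle (step 14), pyranone of the tetrahydrochromone (step 18).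

Key step: step 14

Remark: Ar = 7-methoxy-4-oxo-2-(2-phenylethyl)-4H-chromen-6-yl. Carbohydrate numbering is used up to 18, cyclohexanone numbering for 19–21 and chromone numbering (O1, C2–C4, C4a, C5–C8, C8a) from 25 on. Compound 1 is a catalogue chemical, so the route starts there.

**Route**

Step 1
Reactants: 1 methyl 4,6-O-[(R)-benzylidene]-α-D-glucopyranoside
Product: 2 methyl 4,6-O-benzylidene-2,3-di-O-(4-methylbenzenesulfonyl)-α-D-glucopyranoside
Conditions: TsCl, pyridine, DMAP (cat.), 0 °C → 40 °C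
Reagents that add atoms: 4-methylbenzenesulfonyl chloride (TsCl), Cc1ccc(cc1)S(=O)(=O)Cl
Why: Standard O-sulfonylation of both free secondary hydroxyls under nucleophilic catalysis; no stereocentre is touched.

Step 2
Reactants: 2 methyl 4,6-O-benzylidene-2,3-di-O-tosyl-α-D-glucopyranoside
Product: 4 methyl 2,3-anhydro-4,6-O-benzylidene-α-D-allopyranoside, via 3-O-tosyl 2-alkoxide 3 (not isolated)
Conditions: NaOMe, MeOH–CH2Cl2, reflux
Reagents that add atoms: none
Why: Methoxide cleaves the more exposed 2-O-sulfonate at sulfur and the C2 alkoxide displaces the trans 3-O-tosylate in an intramolecular SN2 reaction, which inverts C3 and gives the allo-epoxide (classical anhydro-sugar formation).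

Step 3
Reactants: 4 methyl 2,3-anhydro-4,6-O-benzylidene-α-D-allopyranoside
Product: 5 methyl 4,6-O-benzylidene-α-D-altropyranoside
Conditions: KOH, H2O–DMSO, 100 °C
Reagents that add atoms: water, O (delivered as the hydroxide of KOH)
Why: Hydroxide opens the conformationally locked epoxide at C2 in the trans-diaxial sense (Fürst–Plattner opening), inverting C2 and giving the altro diol with O2 and O3 both axial.

Step 4
Reactants: 5 methyl 4,6-O-benzylidene-α-D-altropyranoside
Product: 6 methyl 4,6-O-benzylidene-2,3-di-O-(methoxymethyl)-α-D-altropyranoside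
Conditions: MOMCl, i-Pr2NEt, Bu4NI (cat.), CH2Cl2, 40 °C
Reagents that add atoms: chloro(methoxy)methane (MOMCl), COCCl
Why: Williamson-type acetalisation of both axial hydroxyls with the reactive α-chloro ether under amine base; configuration is unchanged.

Step 5
Reactants: 6 methyl 4,6-O-benzylidene-2,3-di-O-(methoxymethyl)-α-D-altropyranoside
Product: 7 methyl 2,3-di-O-(methoxymethyl)-α-D-altropyranoside
Conditions: H2 (1 atm), Pd(OH)2/C, EtOAc–MeOH, rt
Reagents that add atoms: none
Why: Hydrogenolysis of the two benzylic C–O bonds of the acetal frees the 4,6-diol, while MOM ethers and the methyl glycoside are inert to these neutral conditions.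

Step 6
Reactants: 7 methyl 2,3-di-O-(methoxymethyl)-α-D-altropyranoside
Product: 8 methyl 6-O-(tert-butyldiphenylsilyl)-2,3-di-O-(methoxymethyl)-α-D-altropyranoside
Conditions: TBDPSCl, imidazole, DMF, 0 °C → rt
Reagents that add atoms: tert-butyl(chloro)diphenylsilane, CC(C)(C)[Si](Cl)(c1ccccc1)c1ccccc1
Why: Selective silylation: the bulky chlorosilane reacts much faster with the primary 6-OH than with the flanked secondary 4-OH, which is left free for arylation.

Step 7
Reactants: 9 1-(2-hydroxy-4-methoxyphenyl)ethanone (paeonol)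
Product: 10 1-(2-hydroxy-5-iodo-4-methoxyphenyl)ethanone
Conditions: NIS, CF3CO2H (cat.), MeCN, rt
Reagents that add atoms: N-iodosuccinimide, O=C1CCC(=O)N1I
Why: Electrophilic aromatic iodination should occur at C5, para to the phenol and ortho to the methoxy group, because the position between the two oxygens is more hindered.

Step 8
Reactants: 10 1-(2-hydroxy-5-iodo-4-methoxyphenyl)ethanone
Product: 11 1-(2-hydroxy-5-iodo-4-methoxyphenyl)-5-phenylpentane-1,3-dione
Conditions: LiN(SiMe3)2 (3.2 equiv), THF, −78 → −10 °C; then PhCH2CH2COCl, −78 °C → rt; aq. HCl work-up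
Reagents that add atoms: 3-phenylpropanoyl chloride, O=C(Cl)CCc1ccccc1
Why: Claisen-type C-acylation: the phenoxide–enolate dianion is acylated at carbon by the acid chloride and the third equivalent of base holds the product as its enolate until work-up.

Step 9
Reactants: 11 1-(2-hydroxy-5-iodo-4-methoxyphenyl)-5-phenylpentane-1,3-dione
Product: 12 6-iodo-7-methoxy-2-(2-phenylethyl)-4H-chromen-4-one
Conditions: H2SO4 (cat.), AcOH, 90 °C
Reagents that add atoms: none
Why: Acid-catalysed cyclodehydration of the o-hydroxyaryl 1,3-diketone (phenol oxygen onto the distal carbonyl, then loss of water) closes the chromone pyranone ring.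

Step 10
Reactants: 8 methyl 6-O-(tert-butyldiphenylsilyl)-2,3-di-O-(methoxymethyl)-α-D-altropyranoside; 12 6-iodo-7-methoxy-2-(2-phenylethyl)-4H-chromen-4-one
Product: 13 methyl 4-O-Ar-6-O-(tert-butyldiphenylsilyl)-2,3-di-O-(methoxymethyl)-α-D-altropyranoside
Conditions: CuI (20 mol %), 3,4,7,8-tetramethyl-1,10-phenanthroline (40 mol %), Cs2CO3, 4 Å MS, PhMe, 110 °C (12 in excess)
Reagents that add atoms: none
Why: Ullmann-type C–O coupling: the caesium alkoxide of 8 binds the phenanthroline-ligated monovalent copper centre, which activates the C–I bond of 12 and releases the alkyl aryl ether; only the O–H bond is broken, so C4 keeps its configuration.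

Step 11
Reactants: 13 methyl 4-O-Ar-6-O-(tert-butyldiphenylsilyl)-2,3-di-O-(methoxymethyl)-α-D-altropyranoside
Product: 14 methyl 4-O-Ar-2,3-di-O-(methoxymethyl)-α-D-altropyranoside
Conditions: Bu4NF, AcOH, THF, rt
Reagents that add atoms: none
Why: Fluoride cleaves the Si–O bond of the primary silyl ether; acetic acid buffering protects the base-sensitive chromone.

Step 12
Reactants: 14 methyl 4-O-Ar-2,3-di-O-(methoxymethyl)-α-D-altropyranoside
Product: 15 methyl 4-O-Ar-6-deoxy-6-iodo-2,3-di-O-(methoxymethyl)-α-D-altropyranoside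
Conditions: I2, PPh3, imidazole, PhMe, 60 °C
Reagents that add atoms: iodine, II
Why: Appel-type iodination: the alkoxyphosphonium ion of the only free (primary) hydroxyl is displaced by iodide in an SN2 reaction at C6.

Step 13
Reactants: 15 methyl 4-O-Ar-6-deoxy-6-iodo-2,3-di-O-(methoxymethyl)-α-D-altropyranoside
Product: 16 methyl 4-O-Ar-6-deoxy-2,3-di-O-(methoxymethyl)-α-D-arabino-hex-5-enopyranoside
Conditions: DBU, THF, 65 °C
Reagents that add atoms: none
Why: E2 dehydroiodination (H5 and the C6 iodide) by the amidine base gives the exocyclic enol ether; acetals, aryl ether and chromone are inert to it.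

Step 14
Reactants: 16 methyl 4-O-Ar-6-deoxy-2,3-di-O-(methoxymethyl)-α-D-arabino-hex-5-enopyranoside
Product: 19 (2S,3S,4R,5R)-2-(ArO)-5-hydroxy-3,4-bis(methoxymethoxy)cyclohexan-1-one (2,3-cis, 3,4-trans, 4,5-cis), via mercurial hemiketal 17 (not isolated), via mercurio keto-aldehyde 18 (not isolated)
Conditions: Hg(OCOCF3)2 (10 mol %), acetone–H2O (4:1), rt
Reagents that add atoms: water, O
Why: The divalent mercury salt adds to the electron-rich exocyclic enol ether with water entering at C5 (Markovnikov oxymercuration) to give hemiketal 17, which opens and loses methanol to the 6-mercurio 5-keto aldehyde 18; its mercury enolate carbon (sugar C6) then adds to the C1 aldehyde and the mercury salt is released for the next turnover. This is the Ferrier carbocyclisation of 6-deoxyhex-5-enopyranosides to 2-deoxyinososes, applied here to an O4-aryl altro substrate. The six-membered carbocycle closes by a 6-(enolexo)-exo-trig aldol that forms the C4a–C5 bond of the target (sugar C6–C1). The new carbinol centre (target C5) is fixed by a chair-like aldol transition state and should appear trans to the O3 substituent (target C7), that is as the 5-epimer of the target; this is tolerated because C5 is oxidised and reset in steps 20 and 21, while C6, C7 and C8 come unchanged from C2, C3 and C4 of the sugar. The step needs mercuration of the enol ether only, which is secured by its much higher nucleophilicity than the electron-poor chromone C2=C3 bond and the deactivated arenes, and the near-neutral conditions at room temperature should prevent β-elimination of the new hydroxyl or of the C7 alkoxy group.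

Step 15
Reactants: 19 2-(ArO)-5-hydroxy-3,4-bis(methoxymethoxy)cyclohexan-1-one
Product: 20 5-O-(tert-butyldimethylsilyl) ether of 19
Conditions: TBSOTf, 2,6-lutidine, CH2Cl2, −78 °C
Reagents that add atoms: tert-butyldimethylsilyl trifluoromethanesulfonate, CC(C)(C)[Si](C)(C)OS(=O)(=O)C(F)(F)F
Why: O-silylation of the β-hydroxyl with the silyl triflate and a hindered base at low temperature is faster than enolisation or β-elimination of the hydroxy ketone.

Step 16
Reactants: 20 5-O-TBS ether of cyclohexanone 19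
Product: 21 pyrrolidine enamine of 20 with the double bond C1=C6 (towards the CH2, target C4a)
Conditions: pyrrolidine, 4 Å MS, PhH, rt; volatiles removed, used crude
Reagents that add atoms: pyrrolidine, C1CCNC1
Why: Enamine condensation under dehydrating conditions should give the less substituted enamine, since the isomer towards the aryloxy-bearing carbon suffers allylic strain and would place a donor oxygen on the enamine double bond; C8 is therefore not enolised.

Step 17
Reactants: 22 2,2,6-trimethyl-4H-1,3-dioxin-4-one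
Product: 23 2,2-dimethyl-6-(2-phenylethyl)-4H-1,3-dioxin-4-one
Conditions: LiN(i-Pr)2, THF–DMPU, −78 °C; BnBr, −78 → −20 °C
Reagents that add atoms: benzyl bromide, BrCc1ccccc1
Why: Vinylogous enolate alkylation: deprotonation of the 6-methyl group gives the extended lithium dienolate, which the reactive benzylic halide alkylates at the γ-terminus.

Step 18
Reactants: 21 pyrrolidine enamine; 23 2,2-dimethyl-6-(2-phenylethyl)-4H-1,3-dioxin-4-one
Product: 26 8-(ArO)-5-(tert-butyldimethylsilyloxy)-6,7-bis(methoxymethoxy)-2-(2-phenylethyl)-5,6,7,8-tetrahydro-4H-chromen-4-one (5-epi series: O5 cis to O6, trans to O7 and O8), via acylketene 24 (not isolated), via aminal adduct 25 (not isolated)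
Conditions: PhMe, 110 °C; then AcOH, rt
Reagents that add atoms: none
Why: Thermal retro-[4+2] of the dioxinone releases acetone and acylketene 24, which the enamine captures in a [4+2] addition (ketene carbon to C4a, acyl oxygen to C8a); aminal 25 then loses pyrrolidine to give the 4-pyranone, the classical enamine–acylketene pyrone annulation.

Step 19
Reactants: 26 5-O-TBS tetrahydrochromone
Product: 27 8-(ArO)-5-hydroxy-6,7-bis(methoxymethoxy)-2-(2-phenylethyl)-5,6,7,8-tetrahydro-4H-chromen-4-one (5-epimer, O5 cis to O6)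
Conditions: HF·pyridine, pyridine, THF, 0 °C → rt
Reagents that add atoms: none
Why: Buffered fluoride cleaves the secondary silyl ether; MOM ethers, the aryl ether and both pyranones are stable to it.

Step 20
Reactants: 27 5-epi alcohol
Product: 28 8-(ArO)-6,7-bis(methoxymethoxy)-2-(2-phenylethyl)-7,8-dihydro-4H-chromene-4,5(6H)-dione
Conditions: Dess–Martin periodinane, NaHCO3, CH2Cl2, 0 °C → rt; used at once
Reagents that add atoms: none
Why: Dess–Martin oxidation of the secondary carbinol under buffered, essentially neutral conditions erases the C5 configuration without enolising C6.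

Step 21
Reactants: 28 5-ketone
Product: 29 (5S,6R,7S,8S)-8-(ArO)-5-hydroxy-6,7-bis(methoxymethoxy)-2-(2-phenylethyl)-5,6,7,8-tetrahydro-4H-chromen-4-one (O5 trans to O6)
Conditions: NaBH4, CeCl3·7H2O, MeOH–CH2Cl2, −78 °C
Reagents that add atoms: none
Why: Luche 1,2-reduction: with CeCl3 the hydride should attack only the C5 ketone (the pyranone carbonyls are far less electrophilic) and enter axially, anti to the pseudo-axial C6–H of the half-chair that holds the C6 alkoxy group pseudo-equatorial, as in Luche reductions of 6-alkoxycyclohex-2-enones, so the new hydroxyl should be trans to O6 (5S).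

Step 22
Reactants: 29 6,7-di-O-MOM ether of the target
Product: 30 (5S,6R,7S,8S)-5,6,7-trihydroxy-8-{[7-methoxy-4-oxo-2-(2-phenylethyl)-4H-chromen-6-yl]oxy}-2-(2-phenylethyl)-5,6,7,8-tetrahydro-4H-chromen-4-one
Conditions: ZnBr2, n-PrSH, CH2Cl2, 0 °C
Reagents that add atoms: none
Why: Lewis-acid-assisted acetal exchange: ZnBr2 activates each MOM acetal and the thiol captures the methoxymethyl unit, freeing both hydroxyls under conditions mild enough that the C5 carbinol and the C8 aryl ether should not ionise.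

**Compound list**

1 | methyl 4,6-O-[(R)-benzylidene]-α-D-glucopyranoside | CO[C@H]1O[C@@H]2CO[C@@H](c3ccccc3)O[C@H]2[C@H](O)[C@H]1O | starting material
2 | methyl 4,6-O-benzylidene-2,3-di-O-tosyl-α-D-glucopyranoside | CO[C@H]1O[C@@H]2CO[C@@H](c3ccccc3)O[C@H]2[C@H](OS(=O)(=O)c3ccc(C)cc3)[C@H]1OS(=O)(=O)c1ccc(C)cc1 | intermediate
3 | methyl 4,6-O-benzylidene-3-O-tosyl-α-D-glucopyranoside (as sodium 2-alkoxide, not isolated) | CO[C@H]1O[C@@H]2CO[C@@H](c3ccccc3)O[C@H]2[C@H](OS(=O)(=O)c3ccc(C)cc3)[C@H]1O | intermediate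
4 | methyl 2,3-anhydro-4,6-O-benzylidene-α-D-allopyranoside | CO[C@H]1O[C@@H]2CO[C@@H](c3ccccc3)O[C@H]2[C@H]3O[C@@H]13 | intermediate
5 | methyl 4,6-O-benzylidene-α-D-altropyranoside | CO[C@H]1O[C@@H]2CO[C@@H](c3ccccc3)O[C@H]2[C@@H](O)[C@@H]1O | intermediate
6 | methyl 4,6-O-benzylidene-2,3-di-O-(methoxymethyl)-α-D-altropyranoside | CO[C@H]1O[C@@H]2CO[C@@H](c3ccccc3)O[C@H]2[C@@H](OCOC)[C@@H]1OCOC | intermediate
7 | methyl 2,3-di-O-(methoxymethyl)-α-D-altropyranoside | CO[C@H]1O[C@H](CO)[C@@H](O)[C@@H](OCOC)[C@@H]1OCOC | intermediate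
8 | methyl 6-O-(tert-butyldiphenylsilyl)-2,3-di-O-(methoxymethyl)-α-D-altropyranoside | CO[C@H]1O[C@H](CO[Si](c2ccccc2)(c2ccccc2)C(C)(C)C)[C@@H](O)[C@@H](OCOC)[C@@H]1OCOC | intermediate
9 | 1-(2-hydroxy-4-methoxyphenyl)ethanone (paeonol) | COc1ccc(C(C)=O)c(O)c1 | starting material
10 | 1-(2-hydroxy-5-iodo-4-methoxyphenyl)ethanone | COc1cc(O)c(C(C)=O)cc1I | intermediate
11 | 1-(2-hydroxy-5-iodo-4-methoxyphenyl)-5-phenylpentane-1,3-dione | COc1cc(O)c(C(=O)CC(=O)CCc2ccccc2)cc1I | intermediate
12 | 6-iodo-7-methoxy-2-(2-phenylethyl)-4H-chromen-4-one | COc1cc2oc(CCc3ccccc3)cc(=O)c2cc1I | intermediate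
13 | methyl 4-O-Ar-6-O-(tert-butyldiphenylsilyl)-2,3-di-O-(methoxymethyl)-α-D-altropyranoside | COc1cc2oc(CCc3ccccc3)cc(=O)c2cc1O[C@@H]1[C@@H](CO[Si](c2ccccc2)(c2ccccc2)C(C)(C)C)O[C@H](OC)[C@@H](OCOC)[C@@H]1OCOC | intermediate
14 | methyl 4-O-Ar-2,3-di-O-(methoxymethyl)-α-D-altropyranoside | COc1cc2oc(CCc3ccccc3)cc(=O)c2cc1O[C@@H]1[C@@H](CO)O[C@H](OC)[C@@H](OCOC)[C@@H]1OCOC | intermediate
15 | methyl 4-O-Ar-6-deoxy-6-iodo-2,3-di-O-(methoxymethyl)-α-D-altropyranoside | COc1cc2oc(CCc3ccccc3)cc(=O)c2cc1O[C@@H]1[C@@H](CI)O[C@H](OC)[C@@H](OCOC)[C@@H]1OCOC | intermediate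
16 | methyl 4-O-Ar-6-deoxy-2,3-di-O-(methoxymethyl)-α-D-arabino-hex-5-enopyranoside | COc1cc2oc(CCc3ccccc3)cc(=O)c2cc1O[C@@H]1C(=C)O[C@H](OC)[C@@H](OCOC)[C@@H]1OCOC | intermediate
17 | methyl 4-O-Ar-6-deoxy-5-hydroxy-6-(trifluoroacetoxymercurio)-2,3-di-O-(methoxymethyl)-α-D-arabino-hexopyranoside (hemiketal, C5 epimers, not isolated) | COc1cc2oc(CCc3ccccc3)cc(=O)c2cc1O[C@@H]1C(O)(C[Hg]OC(=O)C(F)(F)F)O[C@H](OC)[C@@H](OCOC)[C@@H]1OCOC | intermediate
18 | 4-O-Ar-6-deoxy-6-(trifluoroacetoxymercurio)-2,3-di-O-(methoxymethyl)-D-arabino-hexos-5-ulose (open-chain keto aldehyde, not isolated) | COc1cc2oc(CCc3ccccc3)cc(=O)c2cc1O[C@H](C(=O)C[Hg]OC(=O)C(F)(F)F)[C@@H](OCOC)[C@H](OCOC)C=O | intermediate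
19 | (2S,3S,4R,5R)-2-(ArO)-5-hydroxy-3,4-bis(methoxymethoxy)cyclohexan-1-one | COc1cc2oc(CCc3ccccc3)cc(=O)c2cc1O[C@@H]1C(=O)C[C@@H](O)[C@@H](OCOC)[C@@H]1OCOC | intermediate
20 | 5-O-(tert-butyldimethylsilyl) ether of 19 | COc1cc2oc(CCc3ccccc3)cc(=O)c2cc1O[C@@H]1C(=O)C[C@@H](O[Si](C)(C)C(C)(C)C)[C@@H](OCOC)[C@@H]1OCOC | intermediate
21 | pyrrolidine enamine of 20 (C1=C6 double bond) | COc1cc2oc(CCc3ccccc3)cc(=O)c2cc1O[C@@H]1C(N2CCCC2)=C[C@@H](O[Si](C)(C)C(C)(C)C)[C@@H](OCOC)[C@@H]1OCOC | intermediate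
22 | 2,2,6-trimethyl-4H-1,3-dioxin-4-one | CC1=CC(=O)OC(C)(C)O1 | starting material
23 | 2,2-dimethyl-6-(2-phenylethyl)-4H-1,3-dioxin-4-one | CC1(C)OC(=O)C=C(CCc2ccccc2)O1 | intermediate
24 | 5-phenylpent-1-ene-1,3-dione (acylketene, not isolated) | O=C=CC(=O)CCc1ccccc1 | intermediate
25 | 8a-(pyrrolidin-1-yl)-4a,5,6,7,8,8a-hexahydrochromen-4-one adduct of 21 and 24 (aminal, C4a/C8a undefined, not isolated) | COc1cc2oc(CCc3ccccc3)cc(=O)c2cc1O[C@@H]1C2(N3CCCC3)OC(CCc3ccccc3)=CC(=O)C2[C@@H](O[Si](C)(C)C(C)(C)C)[C@@H](OCOC)[C@@H]1OCOC | intermediate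
26 | 8-(ArO)-5-(tert-butyldimethylsilyloxy)-6,7-bis(methoxymethoxy)-2-(2-phenylethyl)-5,6,7,8-tetrahydro-4H-chromen-4-one (5-epi series) | COc1cc2oc(CCc3ccccc3)cc(=O)c2cc1O[C@@H]1c2oc(CCc3ccccc3)cc(=O)c2[C@@H](O[Si](C)(C)C(C)(C)C)[C@@H](OCOC)[C@@H]1OCOC | intermediate
27 | 8-(ArO)-5-hydroxy-6,7-bis(methoxymethoxy)-2-(2-phenylethyl)-5,6,7,8-tetrahydro-4H-chromen-4-one (5-epimer) | COc1cc2oc(CCc3ccccc3)cc(=O)c2cc1O[C@@H]1c2oc(CCc3ccccc3)cc(=O)c2[C@@H](O)[C@@H](OCOC)[C@@H]1OCOC | intermediate
28 | 8-(ArO)-6,7-bis(methoxymethoxy)-2-(2-phenylethyl)-7,8-dihydro-4H-chromene-4,5(6H)-dione | COc1cc2oc(CCc3ccccc3)cc(=O)c2cc1O[C@@H]1c2oc(CCc3ccccc3)cc(=O)c2C(=O)[C@@H](OCOC)[C@@H]1OCOC | intermediate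
29 | (5S,6R,7S,8S)-8-(ArO)-5-hydroxy-6,7-bis(methoxymethoxy)-2-(2-phenylethyl)-5,6,7,8-tetrahydro-4H-chromen-4-one | COc1cc2oc(CCc3ccccc3)cc(=O)c2cc1O[C@@H]1c2oc(CCc3ccccc3)cc(=O)c2[C@H](O)[C@@H](OCOC)[C@@H]1OCOC | intermediate
30 | (5S,6R,7S,8S)-5,6,7-trihydroxy-8-{[7-methoxy-4-oxo-2-(2-phenylethyl)-4H-chromen-6-yl]oxy}-2-(2-phenylethyl)-5,6,7,8-tetrahydro-4H-chromen-4-one | COc1cc2oc(CCc3ccccc3)cc(=O)c2cc1O[C@@H]1c2oc(CCc3ccccc3)cc(=O)c2[C@H](O)[C@@H](O)[C@@H]1O | target

**Step count**

Total: 22 steps. Longest linear sequence: 18 steps (steps 1–6, 10–16 and 18–22).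

**Steps most likely to fail**

1. Step 10 (O4 arylation). C–O bond formation at the flanked secondary alkoxide may be slow, so that protodeiodination of 12 or base-induced opening of its pyranone ring takes over. Fallback, from 12 and 8 back to 13: the aryl unit would become the nucleophilic partner of an oxidative Chan–Lam-type etherification. Miyaura borylation of 12 (B2pin2, Pd(dppf)Cl2, KOAc, dioxane, 80 °C) should give 7-methoxy-2-(2-phenylethyl)-6-(4,4,5,5-tetramethyl-1,3,2-dioxaborolan-2-yl)-4H-chromen-4-one F1. Treatment with KHF2 in aqueous MeOH should give potassium trifluoro[7-methoxy-4-oxo-2-(2-phenylethyl)-4H-chromen-6-yl]borate F2. F2 would then be coupled with alcohol 8 (Cu(OAc)2·H2O and DMAP as catalysts, 4 Å MS, O2, CH2Cl2, rt) at room temperature without strong base, giving 13.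

2. Step 18 (pyranone annulation, together with the enamine of step 16). The C5 silyloxy group may be lost by β-elimination, C8 may epimerise through enamine–iminium equilibration, pyrrolidine may add to the chromone of the aryl ether, or the acylketene may be consumed before C-acylation. Fallback, from 20 back to 26, without any amine: kinetic deprotonation towards the CH2 (LiN(SiMe3)2, THF, −78 °C) and aldol addition to 5-phenylpent-2-ynal F3 (made from 4-phenylbut-1-yne, n-BuLi and DMF) should give the propargylic aldol 2-(ArO)-5-(tert-butyldimethylsilyloxy)-6-(1-hydroxy-5-phenylpent-2-yn-1-yl)-3,4-bis(methoxymethoxy)cyclohexan-1-one F4. Dess–Martin oxidation would give the ynone 1,3-diketone 2-(ArO)-5-(tert-butyldimethylsilyloxy)-3,4-bis(methoxymethoxy)-6-(5-phenylpent-2-ynoyl)cyclohexan-1-one F5. Its enol oxygen on C8a should close onto the ynone in a 6-endo-dig oxa-Michael addition (K2CO3 cat., MeCN, rt, or AgOTf cat.) to give 26.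

3. Step 21 (C5 reset). Hydride addition may show poor facial selectivity, since attack anti to an axially placed C6 alkoxy group would return the 5-epimer. Ketone 28 may also suffer base-triggered β-elimination of the C7 alkoxy group followed by aromatisation. Fallback, from 27 back to 29, replacing steps 20 and 21 by a stereospecific SN2 inversion: Mitsunobu esterification of 27 with 4-nitrobenzoic acid (PPh3, DIAD, PhMe, 0 °C → rt) should give the inverted ester (5S)-8-(ArO)-6,7-bis(methoxymethoxy)-4-oxo-2-(2-phenylethyl)-5,6,7,8-tetrahydro-4H-chromen-5-yl 4-nitrobenzoate F6, and methanolysis (K2CO3, MeOH, 0 °C) would release 29.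

**Further compounds**

F1 | step 10 | 7-methoxy-2-(2-phenylethyl)-6-(4,4,5,5-tetramethyl-1,3,2-dioxaborolan-2-yl)-4H-chromen-4-one | COc1cc2oc(CCc3ccccc3)cc(=O)c2cc1B1OC(C)(C)C(C)(C)O1
F2 | step 10 | potassium trifluoro[7-methoxy-4-oxo-2-(2-phenylethyl)-4H-chromen-6-yl]borate | COc1cc2oc(CCc3ccccc3)cc(=O)c2cc1[B-](F)(F)F.[K+]
F3 | step 18 | 5-phenylpent-2-ynal | O=CC#CCCc1ccccc1
F4 | step 18 | 2-(ArO)-5-(tert-butyldimethylsilyloxy)-6-(1-hydroxy-5-phenylpent-2-yn-1-yl)-3,4-bis(methoxymethoxy)cyclohexan-1-one | COc1cc2oc(CCc3ccccc3)cc(=O)c2cc1O[C@@H]1C(=O)C(C(O)C#CCCc2ccccc2)[C@@H](O[Si](C)(C)C(C)(C)C)[C@@H](OCOC)[C@@H]1OCOC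
F5 | step 18 | 2-(ArO)-5-(tert-butyldimethylsilyloxy)-3,4-bis(methoxymethoxy)-6-(5-phenylpent-2-ynoyl)cyclohexan-1-one | COc1cc2oc(CCc3ccccc3)cc(=O)c2cc1O[C@@H]1C(=O)C(C(=O)C#CCCc2ccccc2)[C@@H](O[Si](C)(C)C(C)(C)C)[C@@H](OCOC)[C@@H]1OCOC
F6 | step 21 | (5S)-8-(ArO)-6,7-bis(methoxymethoxy)-4-oxo-2-(2-phenylethyl)-5,6,7,8-tetrahydro-4H-chromen-5-yl 4-nitrobenzoate | COc1cc2oc(CCc3ccccc3)cc(=O)c2cc1O[C@@H]1c2oc(CCc3ccccc3)cc(=O)c2[C@H](OC(=O)c2ccc(cc2)[N+](=O)[O-])[C@@H](OCOC)[C@@H]1OCOC
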